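Readings and results are calculated with made-up constants; noise was put on by code.

Late in both earlier runs the share s of target in target plus isomer of the product levels off. The last readings give a plateau p of 15.2% in the north-west run at 2 °C and 20.0% in the south-east run at 22 °C.

all flasks: impurity 1.7 µM
- north-west: substrate 0.034 M; free enzyme 5 µM; temperature 2 °C; run made earlier
- south-east: substrate 0.075 M; free enzyme 5 µM; temperature 22 °C; run made earlier
- maple: substrate 0.050 M; free enzyme 5.0 µM; temperature 37 °C; time 2.0 h
- alder: substrate 0.050 M; free enzyme 5.0 µM; temperature 22 °C; time 2.0 h
- larch: substrate 0.050 M; free enzyme 5.0 µM; temperature 7 °C; time 2.0 h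

- north-west (time / h: target / %, isomer of the product / %): 0.833: 50.0, 15.3; 2.00: 42.3, 31.6; 4.00: 28.0, 56.5; 6.00: 19.5, 65.6; 8.00: 16.1, 72.2; 12.0: 15.7, 75.9; 15.0: 14.2, 79.1
- south-east (time / h: target / %, isomer of the product / %): 0.417: 53.1, 25.9; 0.667: 42.8, 40.9; 0.833: 40.2, 48.1; 1.33: 29.4, 59.7; 2.00: 22.7, 68.4; 3.00: 22.8, 72.9; 5.00: 18.7, 74.9

(standard deviation of a reading: 1 percentage point)

- the flask with the highest share of target in all that became target or isomer of the product ("all alike" if they lie within 1.5 percentage points) (maple / alder / larch / all alike)
- share of target in all that became target or isomer of the product, maple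
- share of target in all that became target or isomer of the product, alder
- share of target in all that became target or isomer of the product, larch

You take over maple, alder and larch, each to be stopped at 2.0 h. Read them by the fraction left, L = (s − p)/(1 − p), the part of the way from pure target to the plateau still to go. If L falls as exp(−λt), the south-east reading at 0.833 h gives a relaxation rate λ of 1.37 /h, and the north-west reading at 4.00 h gives 0.389 /h.

My own reckoning puts larch, at 7 °C, a quarter of the way between the runs, in ln λ and in p. So larch has λ = 0.533 /h, p = 16.4%, L = 0.345 and s = 45.2%. I give alder, at the temperature of the south-east run but with less substrate, the south-east λ and p, so L = 0.0645 and s = 25.1%. For maple I extrapolate p the same way and take that plateau, 23.5%, as my figure. Leave the enzyme and impurity charges alone: both runs were made at 5 µM and 1.7 µM, so λ and p are read at those charges. Stop larch on time: my L for it at 2.0 h is still 0.345.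

The forecast says larch, with 25.5% for maple, 24.5% for alder and 46% for larch, and it keeps maple's figure “unless the enzyme dies at that temperature, which is untested”. My figures for maple and larch are lower than the forecast's, and my figure for alder is higher than the forecast's.

The flasks gave 26.3% in maple, 25.7% in alder and 43.9% in larch, so larch leads.

    free enzyme → unfolded enzyme (k = 2.53 × 10⁻⁴ /min, Ea = 239 kJ/mol)
    substrate + free enzyme → target + free enzyme, rate k2*[substrate]^3*[free enzyme]/(1 + ([substrate]/Kh2)^3) (49.0 mM, k = 6.64 × 10⁵ /M³/s, Ea = 16.0 kJ/mol)
    target + free enzyme ⇌ isomer of the product + free enzyme, rate k3*[free enzyme]*[target] forward; the back reaction follows from the equilibrium constant (K = 2.91, k = 16300 /M/min, Ea = 42.0 kJ/mol, ΔH = −15.0 kJ/mol)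
    free enzyme + impurity → spent catalyst (k = 48200 /M/s, Ea = 34.0 kJ/mol)
    (constants at 37 °C)

Larch's share means L = 0.329, so λ = 0.556 /h against the 0.533 /h reckoned. Alder's neighbour charged with 2.00 µM ended with 15.0% of it free, against 66.0% of 5.0 µM in alder. Scaling λ with free enzyme and keeping p gives λ = 0.125 /h and s = 82.3%, and that neighbour gave 84.7%. Maple held 1.97% of its catalyst as unfolded enzyme at 2.00 h, a step that makes no difference to its share. In alder at 0.104 h, target was made 4.00 times faster than it was used up, each step taken net. By 2.00 h alder made target more slowly than it used it up, the net ratio standing at 0.412.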